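**Plan**

1. Numbering: the core is tetracyclo[6.4.0.0^{2,7}.0^{3,6}]dodecane; ring A = cyclobutane C1-C2-C7-C8, ring B = C2-C3-C6-C7, ring C = C3-C4-C5-C6, six-membered ring = C1, C8-C12, chain on C10.
2. Retrosynthesis: cut the benzyl ethers and the C9=C10 double bond (hydrogenation); cut the chain at C10–C1' back to a C9 ketone (aldol condensation, reductive alkene transposition); cut ring A at C1–C2 and C7–C8 together to give cyclohex-2-enone and bicyclo[2.2.0]hex-2-ene; cut the C2=C7 alkene back to a thiolane sulfone.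
3. Enabling feature: ring A shares its C1–C8 edge with the six-membered ring and its C2–C7 edge with ring B, so with a carbonyl placed at C9 it is the enone–alkene photocycloadduct of a cyclohexenone C=C and a cyclobutene C=C; the cis-anti-cis pattern is what exo attack on the folded bicyclohexene gives.
4. Forward: ring C is bought (cyclobutane anhydride), ring B is made by Ramberg–Bäcklund ring contraction, the six-membered ring is bought, ring A is closed last by an enantioselective [2+2] photocycloaddition; the chain is then joined at C10 and the C9 oxygen removed.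
5. Stereochemistry: C1 (absolute) from the chiral Lewis acid; C2/C7 from exo attack on the meso alkene; C8 by epimerisation to the cis fusion; C3/C6 from the cis anhydride; C10 from convex-face hydrogenation.

Key step: step 8

Assumption: the enantiomer of the prolinol-derived oxazaborolidine–AlBr3 complex is taken to be the one that exposes the Re face of the enone β-carbon, which gives (1S) in ketone 16. The CIP letters at C1 and C7 differ between the ketone series and the target only because substituent priorities change.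

**Step 1**
Reactants: 1 cis-cyclobutane-1,2-dicarboxylic anhydride
Product: 2 cis-1,2-bis(hydroxymethyl)cyclobutane
Conditions: LiAlH4, THF, 0 °C → reflux; aq. NaOH work-up
Reagents that add atoms: none
Why: Hydride reduction of the cyclic anhydride should take both acyl groups to primary alcohols without touching the two cis stereocentres.

**Step 2**
Reactants: 2 cis-1,2-bis(hydroxymethyl)cyclobutane
Product: 3 cis-1,2-bis(methanesulfonyloxymethyl)cyclobutane
Conditions: MsCl, Et3N, CH2Cl2, 0 °C
Reagents that add atoms: methanesulfonyl chloride, CS(=O)(=O)Cl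
Why: Mesylation of the two primary alcohols provides the leaving groups for the double displacement.

**Step 3**
Reactants: 3 cis-1,2-bis(methanesulfonyloxymethyl)cyclobutane
Product: 4 cis-3-thiabicyclo[3.2.0]heptane
Conditions: Na2S·9H2O, DMSO, 100 °C
Reagents that add atoms: sodium sulfide, [Na+].[Na+].[S-2]
Why: Sulfide should displace both mesylates by SN2, the second displacement being a favourable 5-exo-tet closure to the thiolane.

**Step 4**
Reactants: 4 cis-3-thiabicyclo[3.2.0]heptane
Product: 6 2-chloro-3-thiabicyclo[3.2.0]heptane 3,3-dioxide, via α-chloro sulfide 5 (not isolated)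
Conditions: NCS, CH2Cl2, 0 °C → rt; then mCPBA, CH2Cl2, 0 °C → rt
Reagents that add atoms: N-chlorosuccinimide, O=C1CCC(=O)N1Cl; mCPBA, OOC(=O)c1cccc(Cl)c1
Why: NCS chlorinates α to sulfur through a chlorosulfonium/thionium ion (Pummerer-type) and the labile α-chloro sulfide is oxidised at once to the stable α-chloro sulfone; both chloride epimers serve step 5.

**Step 5**
Reactants: 6 2-chloro-3-thiabicyclo[3.2.0]heptane 3,3-dioxide
Product: 8 bicyclo[2.2.0]hex-2-ene, via episulfone 7 (not isolated)
Conditions: KOtBu, DMSO, 20 °C; product distilled under reduced pressure into a −78 °C trap and kept as a CH2Cl2 solution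
Reagents that add atoms: none
Why: Ramberg–Bäcklund reaction: α'-deprotonation, 1,3-displacement of chloride to the episulfone and loss of SO2 should contract the thiolane dioxide to the cyclobutene, with the cis ring fusion carried from 1.

**Step 6**
Reactants: 9 1,3-bis(benzyloxy)propan-2-ol; 10 9-bromonon-1-ene
Product: 11 1,3-bis(benzyloxy)-2-(non-8-en-1-yloxy)propane
Conditions: NaH, Bu4NI (cat.), DMF, 0 °C → rt
Reagents that add atoms: none
Why: Williamson ether synthesis of the secondary alkoxide with an unhindered primary bromide.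

**Step 7**
Reactants: 11 1,3-bis(benzyloxy)-2-(non-8-en-1-yloxy)propane
Product: 13 8-{[1,3-bis(benzyloxy)propan-2-yl]oxy}octanal, via ozonide 12 (not isolated)
Conditions: O3, CH2Cl2, −78 °C; then PPh3, −78 °C → rt
Reagents that add atoms: ozone, [O-][O+]=O
Why: Ozonolysis with reductive work-up should cleave the terminal alkene to the C8 aldehyde, the terminal carbon leaving as formaldehyde, while benzyl ethers tolerate brief ozone exposure at −78 °C.

**Step 8**
Reactants: 14 cyclohex-2-en-1-one; 8 bicyclo[2.2.0]hex-2-ene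
Product: 16 (1S,2S,3S,6R,7S,8S)-tetracyclo[6.4.0.0^{2,7}.0^{3,6}]dodecan-9-one, via trans-fused ketone 15 (not isolated)
Conditions: 8 (3 equiv), AlBr3 adduct of the oxazaborolidine from α,α-bis(3,5-dimethylphenyl)prolinol and 2,4,6-trifluorophenylboronic acid (50 mol %, one catalyst enantiomer, chosen for the required enone face), CH2Cl2, −78 °C, hν (λ = 366 nm); then basic Al2O3, CH2Cl2, rt
Reagents that add atoms: none
Why: Binding of the AlBr3-activated oxazaborolidine to the enone carbonyl shifts the enone absorption to longer wavelength, so at 366 nm almost only the chiral complex is excited; its triplet adds to the C=C of 8 through a triplet 1,4-diradical that closes after intersystem crossing, the closest known reaction type being the chiral oxazaborolidine–AlBr3 catalysed intermolecular [2+2] photocycloaddition of cyclohex-2-enone with simple alkenes. Ring A is closed by an intermolecular [2+2] cycloaddition that forms C1–C2 and C7–C8 (one intermolecular bond, then recombination of the 1,4-diradical to the four-membered ring). C1 is set by the catalyst, whose aryl group shields one face of the bound enone so that the alkene attacks the Re face of the β-carbon; C2 and C7 are set by attack on the convex (exo) face of 8, away from its CH2–CH2 bridge, which places rings A and C anti across ring B, and the six-membered ring turns away from ring B during diradical closure (anti across ring A). C8 is formed partly trans (15) and is epimerised on basic Al2O3 through the enol to the much less strained cis-fused ketone 16, while C3/C6 come unchanged from the meso alkene. The step needs cross-addition over enone dimerisation (secured by an excess of the non-absorbing alkene, recovered by distillation), exo and anti approach (secured by the folded shape of 8), and survival of the strained alkene towards the Lewis acid (−78 °C, CH2Cl2).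

**Step 9**
Reactants: 16 (1S,2S,3S,6R,7S,8S)-tetracyclo[6.4.0.0^{2,7}.0^{3,6}]dodecan-9-one; 13 8-{[1,3-bis(benzyloxy)propan-2-yl]oxy}octanal
Product: 17 (1S,2S,3S,6R,7S,8S)-10-(8-{[1,3-bis(benzyloxy)propan-2-yl]oxy}-1-hydroxyoctyl)tetracyclo[6.4.0.0^{2,7}.0^{3,6}]dodecan-9-one (diastereomer mixture at C10 and the carbinol carbon)
Conditions: LiN(iPr)2 (LDA), THF, −78 °C; then 13, −78 °C; AcOH quench
Reagents that add atoms: none
Why: Kinetic deprotonation should occur at the C10 methylene and not at the cyclobutane methine C8, and the lithium enolate adds to the aldehyde (directed aldol addition); the two new stereocentres are erased in steps 10 and 12, so their mixture is of no consequence.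

**Step 10**
Reactants: 17 aldol adduct
Product: 19 (1S,2S,3S,6R,7S,8S,E)-10-(8-{[1,3-bis(benzyloxy)propan-2-yl]oxy}octylidene)tetracyclo[6.4.0.0^{2,7}.0^{3,6}]dodecan-9-one, via mesylate 18 (not isolated)
Conditions: MsCl, Et3N, CH2Cl2, 0 °C; then DBU, rt
Reagents that add atoms: none
Why: Mesylation and E1cB elimination should give the conjugated (E)-alkylidene ketone; C8 can only epimerise to the cis fusion it already has, and any drift to the endocyclic C10=C11 enone is harmless because it converges on the same alkene in step 12.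

**Step 11**
Reactants: 19 (E)-alkylidene ketone
Product: 20 p-toluenesulfonylhydrazone of 19
Conditions: TsNHNH2, AcOH (cat.), EtOH, 50 °C
Reagents that add atoms: p-toluenesulfonyl hydrazide, Cc1ccc(cc1)S(=O)(=O)NN
Why: Condensation of the ketone with the sulfonyl hydrazide gives the α,β-unsaturated tosylhydrazone (hydrazone formation); the C=N geometry is irrelevant.

**Step 12**
Reactants: 20 p-toluenesulfonylhydrazone of 19
Product: 23 (1S,2S,3S,6R,7S,8S)-10-(8-{[1,3-bis(benzyloxy)propan-2-yl]oxy}octyl)tetracyclo[6.4.0.0^{2,7}.0^{3,6}]dodec-9-ene, via N-boryl hydrazine 21 (not isolated), via allylic diazene 22 (not isolated)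
Conditions: catecholborane, CHCl3, 0 °C → rt; then NaOAc·3H2O, 60 °C
Reagents that add atoms: none
Why: Catecholborane reduction of an α,β-unsaturated tosylhydrazone (Kabalka-type reductive alkene transposition): 1,2-hydride addition to C=N, acetate-induced loss of sulfinate to the allylic diazene and concerted retro-ene loss of N2 should move the double bond to C9=C10, remove the oxygen and deliver H to the side-chain carbon, with no cation or radical next to strained ring A.

**Step 13**
Reactants: 23 dodec-9-ene dibenzyl ether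
Product: 24 2-({8-[(1R,2S,3S,6R,7R,8S,10S)-tetracyclo[6.4.0.0^{2,7}.0^{3,6}]dodecan-10-yl]octyl}oxy)propane-1,3-diol (CNP0193334.1)
Conditions: H2 (1 atm), Pd/C, EtOAc/EtOH, rt
Reagents that add atoms: none
Why: Heterogeneous hydrogenation should add H2 to C9=C10 from the convex face carrying H-1/H-8 (ring A with H-2/H-7 blocks the other face), so H-10 ends cis to H-8 and C10 is S, and the same catalyst hydrogenolyses both benzyl ethers while the cyclobutane σ bonds should stay intact at 1 atm and rt.

**Compound list**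

1 | cis-cyclobutane-1,2-dicarboxylic anhydride (meso) | O=C1OC(=O)[C@H]2CC[C@@H]12 | starting material
2 | cis-1,2-bis(hydroxymethyl)cyclobutane (meso) | OC[C@H]1CC[C@H]1CO | intermediate
3 | cis-1,2-bis(methanesulfonyloxymethyl)cyclobutane | CS(=O)(=O)OC[C@H]1CC[C@H]1COS(C)(=O)=O | intermediate
4 | cis-3-thiabicyclo[3.2.0]heptane | C1SC[C@H]2CC[C@@H]12 | intermediate
5 | 2-chloro-3-thiabicyclo[3.2.0]heptane (cis fusion, racemic, both C2 epimers) | ClC1SC[C@H]2CC[C@@H]12 | intermediate
6 | 2-chloro-3-thiabicyclo[3.2.0]heptane 3,3-dioxide (cis fusion, racemic, both C2 epimers) | ClC1S(=O)(=O)C[C@H]2CC[C@@H]12 | intermediate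
7 | 3-thiatricyclo[3.2.0.0^{2,4}]heptane 3,3-dioxide (episulfone, cis-fused cyclobutane) | O=S1(=O)C2C1[C@H]1CC[C@@H]21 | intermediate
8 | bicyclo[2.2.0]hex-2-ene (cis-fused, meso) | C1=C[C@H]2CC[C@@H]12 | intermediate
9 | 1,3-bis(benzyloxy)propan-2-ol | OC(COCc1ccccc1)COCc1ccccc1 | starting material
10 | 9-bromonon-1-ene | C=CCCCCCCCBr | starting material
11 | 1,3-bis(benzyloxy)-2-(non-8-en-1-yloxy)propane | C=CCCCCCCCOC(COCc1ccccc1)COCc1ccccc1 | intermediate
12 | 3-(7-{[1,3-bis(benzyloxy)propan-2-yl]oxy}heptyl)-1,2,4-trioxolane (ozonide of 11) | C1(CCCCCCCOC(COCc2ccccc2)COCc2ccccc2)OCOO1 | intermediate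
13 | 8-{[1,3-bis(benzyloxy)propan-2-yl]oxy}octanal | O=CCCCCCCCOC(COCc1ccccc1)COCc1ccccc1 | intermediate
14 | cyclohex-2-en-1-one | O=C1C=CCCC1 | starting material
15 | (1S,2S,3S,6R,7S,8R)-tetracyclo[6.4.0.0^{2,7}.0^{3,6}]dodecan-9-one (trans-fused at C1–C8) | O=C1CCC[C@@H]2[C@@H]1[C@H]1[C@@H]3CC[C@@H]3[C@@H]21 | intermediate
16 | (1S,2S,3S,6R,7S,8S)-tetracyclo[6.4.0.0^{2,7}.0^{3,6}]dodecan-9-one (cis-anti-cis-anti-cis) | O=C1CCC[C@@H]2[C@H]1[C@H]1[C@@H]3CC[C@@H]3[C@@H]21 | intermediate
17 | (1S,2S,3S,6R,7S,8S)-10-(8-{[1,3-bis(benzyloxy)propan-2-yl]oxy}-1-hydroxyoctyl)tetracyclo[6.4.0.0^{2,7}.0^{3,6}]dodecan-9-one (mixture at C10 and carbinol carbon) | O=C1C(C(O)CCCCCCCOC(COCc2ccccc2)COCc2ccccc2)CC[C@@H]2[C@H]1[C@H]1[C@@H]3CC[C@@H]3[C@@H]21 | intermediate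
18 | methanesulfonate of 17 | O=C1C(C(OS(C)(=O)=O)CCCCCCCOC(COCc2ccccc2)COCc2ccccc2)CC[C@@H]2[C@H]1[C@H]1[C@@H]3CC[C@@H]3[C@@H]21 | intermediate
19 | (1S,2S,3S,6R,7S,8S,E)-10-(8-{[1,3-bis(benzyloxy)propan-2-yl]oxy}octylidene)tetracyclo[6.4.0.0^{2,7}.0^{3,6}]dodecan-9-one | O=C1/C(=C/CCCCCCCOC(COCc2ccccc2)COCc2ccccc2)CC[C@@H]2[C@H]1[C@H]1[C@@H]3CC[C@@H]3[C@@H]21 | intermediate
20 | p-toluenesulfonylhydrazone of 19 (C=N geometry not defined) | Cc1ccc(cc1)S(=O)(=O)NN=C1/C(=C/CCCCCCCOC(COCc2ccccc2)COCc2ccccc2)CC[C@@H]2[C@H]1[C@H]1[C@@H]3CC[C@@H]3[C@@H]21 | intermediate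
21 | N-(1,3,2-benzodioxaborol-2-yl)-N'-tosyl hydrazine at C9 (hydride adduct of 20, C9 not defined) | Cc1ccc(cc1)S(=O)(=O)NN(B1Oc2ccccc2O1)C1/C(=C/CCCCCCCOC(COCc2ccccc2)COCc2ccccc2)CC[C@@H]2[C@H]1[C@H]1[C@@H]3CC[C@@H]3[C@@H]21 | intermediate
22 | C9 allylic diazene (C9 not defined) | N=NC1/C(=C/CCCCCCCOC(COCc2ccccc2)COCc2ccccc2)CC[C@@H]2[C@H]1[C@H]1[C@@H]3CC[C@@H]3[C@@H]21 | intermediate
23 | (1S,2S,3S,6R,7S,8S)-10-(8-{[1,3-bis(benzyloxy)propan-2-yl]oxy}octyl)tetracyclo[6.4.0.0^{2,7}.0^{3,6}]dodec-9-ene | c1ccccc1COCC(COCc1ccccc1)OCCCCCCCCC1=C[C@@H]2[C@H]3[C@@H]4CC[C@@H]4[C@H]3[C@@H]2CC1 | intermediate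
24 | 2-({8-[(1R,2S,3S,6R,7R,8S,10S)-tetracyclo[6.4.0.0^{2,7}.0^{3,6}]dodecan-10-yl]octyl}oxy)propane-1,3-diol | OCC(CO)OCCCCCCCC[C@H]1CC[C@@H]2[C@H](C1)[C@H]1[C@@H]3CC[C@@H]3[C@@H]21 | target

**Step count and risks**

Total steps: 13. Longest linear sequence: 11 (steps 1–5, then 8–13); the aldehyde branch (steps 6–7) joins at step 9.

Steps most likely to fail:

1. Step 8. The strained alkene may be opened or oligomerised by the strong Lewis acid, or the catalyst may discriminate the enone faces poorly with this alkene. The fallback sets out from 14 and 8. Uncatalysed irradiation (λ = 350 nm, CH2Cl2) followed by basic Al2O3 should give 16 as a racemate with its enantiomer, the (1R,2R,3R,6S,7R,8R)-ketone F1. Ketalisation with (1R,2R)-1,2-diphenylethane-1,2-diol (PPTS, benzene, Dean–Stark) should give the diastereomeric spiro-dioxolanes, the ketal of 16 F2 and the ketal of the enantiomer F3, which are separated by chromatography or crystallisation. Hydrolysis of F2 (2 M HCl, THF, 40 °C) returns enantiopure 16, where the route is rejoined.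

2. Step 13. Facial selectivity at C10 may be poor, or the double bond may migrate on palladium before reduction. The fallback sets out from 23 and uses catalyst control on top of the substrate bias. Homogeneous hydrogenation with the matched antipode of [Ir(cod)(tBu-PHOX)]BArF (H2, 50 bar, CH2Cl2) should give the saturated dibenzyl ether F4. Separate hydrogenolysis (H2, Pd(OH)2/C, EtOAc) then gives 24.

3. Step 12. Conjugate addition of the hydrazide or of hydride may compete, and sulfinate loss at the hindered C9 may be sluggish. The fallback sets out from 19. Conjugate reduction with LiBH(sBu)3 (THF, −78 °C) and trapping of the regiodefined enolate with PhNTf2 should give the C9 enol triflate F5. Reduction of the triflate with Pd(OAc)2, PPh3, Bu3N and HCO2H (DMF, 60 °C) gives 23, where the route is rejoined.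

**Further compounds**

F1 | step 8 | (1R,2R,3R,6S,7R,8R)-tetracyclo[6.4.0.0^{2,7}.0^{3,6}]dodecan-9-one (enantiomer of 16) | O=C1CCC[C@H]2[C@@H]1[C@@H]1[C@H]3CC[C@H]3[C@H]21
F2 | step 8 | (4R,5R)-4,5-diphenyl-1,3-dioxolane ketal of 16 | c1ccccc1[C@H]5OC2(CCC[C@@H]3[C@H]2[C@H]2[C@@H]4CC[C@@H]4[C@@H]32)O[C@@H]5c1ccccc1
F3 | step 8 | (4R,5R)-4,5-diphenyl-1,3-dioxolane ketal of the enantiomer of 16 | c1ccccc1[C@H]5OC2(CCC[C@H]3[C@@H]2[C@@H]2[C@H]4CC[C@H]4[C@H]32)O[C@@H]5c1ccccc1
F4 | step 13 | 1,3-bis(benzyloxy)-2-({8-[(1R,2S,3S,6R,7R,8S,10S)-tetracyclo[6.4.0.0^{2,7}.0^{3,6}]dodecan-10-yl]octyl}oxy)propane | c1ccccc1COCC(COCc1ccccc1)OCCCCCCCC[C@H]1CC[C@@H]2[C@H](C1)[C@H]1[C@@H]3CC[C@@H]3[C@@H]21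
F5 | step 12 | (1S,2S,3S,6R,7S,8S)-10-(8-{[1,3-bis(benzyloxy)propan-2-yl]oxy}octyl)tetracyclo[6.4.0.0^{2,7}.0^{3,6}]dodec-9-en-9-yl trifluoromethanesulfonate | FC(F)(F)S(=O)(=O)OC1=C(CCCCCCCCOC(COCc2ccccc2)COCc2ccccc2)CC[C@@H]2[C@H]1[C@H]1[C@@H]3CC[C@@H]3[C@@H]21
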